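## The problem

Agrandol (15) is (2S)-5,7-dihydroxy-6-methoxy-8-(3-methylbut-2-en-1-yl)flavanone. It is a chroman-4-one whose pyranone (ring C: O1, C2, C3, C4, C4a, C8a) is fused to a benzene ring (ring A: C4a, C5–C8, C8a) with no hydrogen left, and C2 carries an unsubstituted phenyl group (ring B). Ring A holds three neighbouring oxygens of which only the middle one, at C6, is methylated, and a prenyl group on C8 between the 7-hydroxyl and O1. A synthesis must therefore tell the C6 oxygen from its neighbours from the start and put the prenyl group on carbon, not oxygen. C2 is the only stereocentre, so no other centre can steer it, and its S configuration must come from a chiral catalyst or a chiral building block. Once made it is fragile: C2 is β to the ketone and O1 is a phenoxide leaving group, so base opens ring C by retro-oxa-Michael elimination and recloses it without selectivity. The prenyl double bond beside the free 7-hydroxyl is the second weak spot: acid closes it to a 2,2-dimethylchroman, hydrogenation saturates it and electrophilic oxidants attack it. Protecting groups must therefore leave without strong acid, strong base or hydrogen, and the prenyl group should enter after any strongly acidic operation. The feature that opens a short route lies in ring C. C2 (with ring B) and C3 are simply the two carbons of styrene, and C4 is an oxygen-bearing carbon on C4a, ortho to the O1-bearing C8a, that is, the formyl carbon of a salicylaldehyde. At the oxidation level of a C4 ether, the unit O1–C8a–C4a–C4 is a 4-alkoxy ortho-quinone methide, a heterodiene able to take up styrene across O1 and C4.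

## Retrosynthesis

**Deprotection (15 from 14).** The two O–Si bonds at the 5- and 7-oxygens are cut last. tert-Butyldimethylsilyl ethers are preferred to methoxymethyl ethers, which need acid at the end and would not outlast the acid of the ring-forming step. They are also preferred to benzyl ethers, whose hydrogenolysis would reduce the prenyl group. Aryl silyl ethers withstand strong acid and leave with buffered fluoride. Precursor 14 is no simpler in skeleton; the forward step need only stay close to neutral so that C2 and the prenyl group are untouched.

**Prenyl group (14 from 12 and 13).** The bond between C8 and the prenyl CH2 is cut, giving aryl bromide 12 and prenylstannane 13. A late cross-coupling is preferred to carrying the prenyl group through the route, because the alkene would survive neither the strong acid that closes ring C nor the quinone oxidant that makes the ketone. Friedel–Crafts prenylation is no option on the fully protected ring. The cut removes five carbons and leaves a bromide at the one position of ring A that no other substituent claims. The forward reaction must couple at a bromide flanked by two oxygen substituents and deliver the prenyl group through its unsubstituted terminus.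

**Ketone (12 from 11).** No skeletal bond is cut. The C4 carbonyl is traced back to a C4 methyl ether, so that 12 derives from 4-methoxyflavan 11 by oxidation of the C4–H bond. This is better than a flavan without oxygen at C4, which would need a C–H oxygenation and then a second oxidation. It also makes the C4 configuration of 11 irrelevant. The forward step must abstract hydride from C4 and not from C2; the three oxygen donors of ring A and the methoxy group on C4 should ensure this.

**Ring C (11 from 6, 7 and 8).** The bonds O1–C2 and C3–C4 are cut together. Ring C falls apart into bromosalicylaldehyde 6, styrene (8) and trimethyl orthoformate (7). The orthoformate turns the aldehyde into acetal 9, which loses methanol to give the 4-methoxy ortho-quinone methide 10. The neighbouring cuts are weaker. Closing O1–C2 alone by conjugate addition is the reversible process that racemises flavanones. Closing C4–C4a by acylation requires the stereocentre to be made beforehand in an open chain that eliminates aryloxide easily. The double cut removes the ring, the stereocentre and eight carbons at once and leaves three achiral components, two of them bulk chemicals. The bromine in 6 is deliberate. Without it the only free carbon of this electron-rich ring would be a better nucleophile than styrene towards the cation derived from 10, and the same bromine later serves as the coupling handle. The forward reaction must control C2 absolutely through a chiral acid, place oxygen on the benzylic carbon, and give a product that does not ionise again at C2.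

**Salicylaldehyde (6 from 5 from 4).** The C–Br bond and then the C–CHO bond are cut. Bromination follows formylation because 5 has a single free ring carbon, so mono- versus dibromination is not an issue. Formylation of phenol 4 poses no regiochemical question either: its two ortho carbons are equivalent and the para carbon bears the methoxy group. Phenol 4 is symmetrical and two substituents simpler than 6. The formylation must respect the silyl ethers and work next to a bulky silyloxy group.

**Phenol (4 from 2 through 3; 2 from 1).** The C–O bond of the phenolic hydroxyl is cut, leading through aryl boronate 3 to arene 2, and two O–Si cuts then give 2-methoxyresorcinol (1). The hydroxyl of 4 is meta to both silyloxy groups. Electrophilic substitution of 2 cannot create that relationship, but sterically controlled C–H borylation gives it directly, because C5 is the only C–H of 2 without an ortho neighbour. A Baeyer–Villiger degradation route to the same phenol would be two to three steps longer. Diol 1 is commercial and already carries the methyl group on the middle oxygen, so the differentiation of the three ring A oxygens costs nothing.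

## Roads not taken

**Alternative 1:** The cut runs through ring A itself (C7–C8, C8a–C4a and C6–C7 in flavanone numbering). Cyclobutenone A2 would be heated with the prenyl-bearing siloxyalkyne A3 in a Danheiser benzannulation: electrocyclic opening to a vinylketene, [2+2] addition of A3, a second opening and a 6π closure. The product is phenol A1, with the free hydroxyl on the future C7, the prenyl group on C8, the silyloxy group on C8a, ethoxy on C5 and methoxy on C6.
- Merits: every ring A substituent is placed without a regiochemical question, the prenyl group enters in a neutral thermal step, and no crowded cross-coupling is needed. In this respect it is better than the chosen plan, which has a late Stille coupling at a hindered bromide to set against it.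
- Weak points: the key step is spent on a benzene ring that can be bought with three oxygens in place (1). Ring C and C2 are not addressed at all. A1 would still need C-acylation at C4a beside an acid-sensitive prenyl group, an enantioselective oxa-Michael closure (reversible and poorly controlled for unactivated substrates), and selective cleavage of the ethyl ether. A2 and A3 are themselves multistep.
- Comparison: the road is longer and leaves the only stereocentre unsolved, whereas the chosen plan makes ring C and C2 in one operation.

**Alternative 2:** The cut is C2–C3. Diazoketone A4 would lose nitrogen under dirhodium tetrakis[N-phthaloyl-tert-leucinate], Rh2(PTTL)4 (enantiomer chosen for the required C2 configuration), and the carbene would insert into a benzylic C–H bond of the neighbouring benzyl ether. This closes the pyranone and gives A5, which is the same compound as 14.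
- Merits: the flavanone arrives at the right oxidation level with the prenyl group in place, and only desilylation remains, against three steps after the key step in the chosen plan. The stereocentre is made in the ring-forming event.
- Weak points: an acceptor-only carbene next to an ether oxygen prefers the oxygen lone pair, and the resulting oxonium ylide shifts its benzyl group to give a five-membered benzofuranone. Insertion that closes a six-membered ring is disfavoured against such five-membered pathways. The prenyl alkene and the benzyl ring are further carbene traps. Enantiocontrol for this insertion mode has little support. A4 requires a hexasubstituted benzoic acid carried through acid activation and diazomethane acylation with the prenyl group present.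
- Comparison: the endgame is shorter, but the chemoselectivity problem is built into the substrate. In the chosen plan the competing nucleophile is removed by the bromine of 6.

**Alternative 3:** The cut is O1–C8a. Bromo alcohol A6, with the (S)-carbinol made beforehand by asymmetric ketone reduction, would be cyclised with Pd(OAc)2, 2-(di-tert-butylphosphino)-1,1'-binaphthyl and Cs2CO3 to flavan A7.
- Merits: the carbinol carbon is not touched when the aryl–oxygen bond forms, so the C2 configuration rests on a very reliable reduction. In certainty of enantiopurity this road is better than the chosen one.
- Weak points: the bromide sits between the prenyl-bearing C8 and the side chain on C4a in a hexasubstituted, electron-rich ring, so oxidative addition is slow. The secondary benzylic alkoxide on palladium can undergo β-hydride elimination, giving a ketone and a reduced arene. A6 needs a long linear build-up with four different oxygen functions and a differentiated 1,3-diol. After the coupling three more operations follow, ending with acid removal of two methoxymethyl ethers beside the prenyl group.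
- Comparison: the chosen plan sets against the safer stereocentre its brevity (eight steps from three commercial components) and a resolution-based fallback for C2.

Key step: step 5

Assumption 1: the sense of induction of the chiral acid in step 5 cannot be predicted with confidence. The acid HN[P(=NSO2CF3)(O2R*)]2, with O2R* = 3,3'-bis[3,5-bis(trifluoromethyl)phenyl]-1,1'-binaphthalene-2,2'-diolate, is used as the enantiomer that gives the (2S) series.

Assumption 2: quinone methide 10 is drawn neutral. Under the acid it reacts as its O-protonated form, an oxocarbenium ion paired with the chiral anion.

## Route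

Step 1
Reactants: 1 2-methoxybenzene-1,3-diol (2-methoxyresorcinol)
Product: 2 1,3-bis(tert-butyldimethylsilyloxy)-2-methoxybenzene
Conditions: TBSCl, imidazole, DMF, rt
Reagents that add atoms: tert-butyldimethylsilyl chloride, CC(C)(C)[Si](C)(C)Cl
Why: Imidazole-promoted silylation of phenols; the two hydroxyls are equivalent, and the aryl silyl ethers formed tolerate acid, oxidants and the later coupling.

Step 2
Reactants: 2 1,3-bis(tert-butyldimethylsilyloxy)-2-methoxybenzene
Product: 4 3,5-bis(tert-butyldimethylsilyloxy)-4-methoxyphenol, via aryl pinacol boronate 3 (not isolated)
Conditions: [Ir(OMe)(cod)]2 (cat.), 4,4'-di-tert-butyl-2,2'-bipyridine, B2pin2, THF, 80 °C; then Oxone, acetone/H2O, 0 °C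
Reagents that add atoms: bis(pinacolato)diboron, CC1(C)OB(OC1(C)C)B1OC(C)(C)C(C)(C)O1 (boryl group of 3 only); potassium peroxymonosulfate (Oxone), [K+].[O-]S(=O)(=O)OO (phenolic oxygen of 4)
Why: Iridium-catalysed C–H borylation is governed by sterics and should occur at C5, the only C–H without an ortho substituent; the one-pot oxidation of the C–B bond by peroxymonosulfate is the established borylation/oxidation route to meta-substituted phenols.

Step 3
Reactants: 4 3,5-bis(tert-butyldimethylsilyloxy)-4-methoxyphenol
Product: 5 4,6-bis(tert-butyldimethylsilyloxy)-2-hydroxy-5-methoxybenzaldehyde
Conditions: MgCl2, Et3N, (CH2O)n, MeCN, reflux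
Reagents that add atoms: formaldehyde (as paraformaldehyde), C=O
Why: Casnati–Skattebøl ortho-formylation: the magnesium phenoxide delivers formaldehyde to an ortho carbon and a second equivalent accepts hydride to give the aldehyde; both ortho carbons are equivalent and the para carbon is blocked, so only one salicylaldehyde can form.

Step 4
Reactants: 5 4,6-bis(tert-butyldimethylsilyloxy)-2-hydroxy-5-methoxybenzaldehyde
Product: 6 3-bromo-4,6-bis(tert-butyldimethylsilyloxy)-2-hydroxy-5-methoxybenzaldehyde
Conditions: NBS, MeCN, 0 °C
Reagents that add atoms: N-bromosuccinimide, O=C1CCC(=O)N1Br
Why: Electrophilic aromatic bromination at the only unsubstituted ring carbon, which is ortho to the free hydroxyl and to one silyloxy group and para to the other; the bromine caps this nucleophilic carbon before the acid step and is the later coupling handle.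

Step 5
Reactants: 6 3-bromo-4,6-bis(tert-butyldimethylsilyloxy)-2-hydroxy-5-methoxybenzaldehyde; 7 trimethyl orthoformate; 8 styrene
Product: 11 (2S)-8-bromo-5,7-bis(tert-butyldimethylsilyloxy)-4,6-dimethoxyflavan (mixture of C4 epimers), via dimethyl acetal 9 (not isolated), via methoxy ortho-quinone methide 10 (not isolated)
Conditions: 7 (2 equiv), 8 (3 equiv), chiral imidodiphosphorimidate acid HN[P(=NSO2CF3)(O2R*)]2 (5 mol %, enantiomer chosen for the 2S configuration of 11), CH2Cl2, −40 °C
Reagents that add atoms: none
Why: Proposed new method: the acid and 7 convert 6 into acetal 9, which loses methanol to the O-protonated form of quinone methide 10, an aryl-stabilised oxocarbenium ion held as a contact ion pair with the chiral anion through the phenolic O–H; the CH2 terminus of 8 attacks C4 and the phenolic oxygen captures the developing benzylic cation at C2. The closest known reaction types are the racemic Brønsted acid-catalysed condensation of salicylaldehydes, orthoformates and styrenes to 2-aryl-4-alkoxychromans and chiral acid-catalysed [4+2] cycloadditions of ortho-quinone methides with styrenes; running the alkoxy-substituted quinone methide under a chiral confined anion is the new element. The pyran ring closes by an inverse-demand hetero-[4+2] annulation, asynchronous in that C3–C4 forms first and O1–C2 then closes the six-membered ring within the ion pair. The C2 configuration is set in the O1–C2 bond-forming event by the chiral anion, which shields one face of the styrene-derived cation; the C4 epimer ratio (2,4-cis expected to dominate) is irrelevant because C4 becomes the ketone. Regiochemistry follows the polarisation of styrene, oxygen going to the benzylic carbon. The step needs enantiocontrol at C2 independent of C4, which requires ring closure to be faster than rotation of the open cation, and chemoselectivity for styrene over arene nucleophiles, which the bromine on the only free ring carbon secures. Low temperature guards against acid-induced reopening of the O1–C2 bond.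

Step 6
Reactants: 11 (2S)-8-bromo-5,7-bis(tert-butyldimethylsilyloxy)-4,6-dimethoxyflavan (mixture of C4 epimers)
Product: 12 (2S)-8-bromo-5,7-bis(tert-butyldimethylsilyloxy)-6-methoxyflavanone
Conditions: DDQ, CH2Cl2/H2O (10:1), 0 °C to rt
Reagents that add atoms: water, O
Why: DDQ oxidation of a benzylic ether: hydride abstraction from C4–H gives an oxocarbenium ion stabilised by the C4 methoxy group and the ortho and para oxygens of ring A, water adds and methanol is lost to leave the ketone; DDQ oxidation at C4 of flavans is established, both C4 epimers converge and C2 is not involved.

Step 7
Reactants: 12 (2S)-8-bromo-5,7-bis(tert-butyldimethylsilyloxy)-6-methoxyflavanone; 13 tributyl(3-methylbut-2-en-1-yl)stannane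
Product: 14 (2S)-5,7-bis(tert-butyldimethylsilyloxy)-6-methoxy-8-(3-methylbut-2-en-1-yl)flavanone
Conditions: Pd(PPh3)4 (10 mol %), DMF, 90 °C
Reagents that add atoms: none
Why: Stille coupling: zerovalent palladium inserts into the C8–Br bond, the prenyl group is transferred from tin, and reductive elimination at the less substituted allyl terminus gives the linear prenyl arene; the medium is neutral, so the silyl ethers and the C2 centre of the flavanone are not at risk.

Step 8
Reactants: 14 (2S)-5,7-bis(tert-butyldimethylsilyloxy)-6-methoxy-8-(3-methylbut-2-en-1-yl)flavanone
Product: 15 agrandol, (2S)-5,7-dihydroxy-6-methoxy-8-(3-methylbut-2-en-1-yl)flavanone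
Conditions: TBAF, AcOH, THF, 0 °C
Reagents that add atoms: none
Why: Fluoride-induced cleavage of the aryl silyl ethers; acetic acid buffers the phenoxides so the flavanone cannot open by retro-oxa-Michael elimination (which would racemise C2), and the near-neutral medium spares the prenyl group beside the free 7-hydroxyl.

## Compound list

1 | 2-methoxybenzene-1,3-diol (2-methoxyresorcinol) | COc1c(O)cccc1O | starting material
2 | 1,3-bis(tert-butyldimethylsilyloxy)-2-methoxybenzene | COc1c(O[Si](C)(C)C(C)(C)C)cccc1O[Si](C)(C)C(C)(C)C | intermediate
3 | 2-[3,5-bis(tert-butyldimethylsilyloxy)-4-methoxyphenyl]-4,4,5,5-tetramethyl-1,3,2-dioxaborolane | COc1c(O[Si](C)(C)C(C)(C)C)cc(B2OC(C)(C)C(C)(C)O2)cc1O[Si](C)(C)C(C)(C)C | intermediate (not isolated)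
4 | 3,5-bis(tert-butyldimethylsilyloxy)-4-methoxyphenol | COc1c(O[Si](C)(C)C(C)(C)C)cc(O)cc1O[Si](C)(C)C(C)(C)C | intermediate
5 | 4,6-bis(tert-butyldimethylsilyloxy)-2-hydroxy-5-methoxybenzaldehyde | O=Cc1c(O)cc(O[Si](C)(C)C(C)(C)C)c(OC)c1O[Si](C)(C)C(C)(C)C | intermediate
6 | 3-bromo-4,6-bis(tert-butyldimethylsilyloxy)-2-hydroxy-5-methoxybenzaldehyde | O=Cc1c(O)c(Br)c(O[Si](C)(C)C(C)(C)C)c(OC)c1O[Si](C)(C)C(C)(C)C | intermediate
7 | trimethyl orthoformate | COC(OC)OC | starting material
8 | styrene | C=Cc1ccccc1 | starting material
9 | 2-bromo-3,5-bis(tert-butyldimethylsilyloxy)-6-(dimethoxymethyl)-4-methoxyphenol | COC(OC)c1c(O)c(Br)c(O[Si](C)(C)C(C)(C)C)c(OC)c1O[Si](C)(C)C(C)(C)C | intermediate (not isolated)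
10 | 2-bromo-3,5-bis(tert-butyldimethylsilyloxy)-4-methoxy-6-(methoxymethylidene)cyclohexa-2,4-dien-1-one | COC=C1C(=O)C(Br)=C(O[Si](C)(C)C(C)(C)C)C(OC)=C1O[Si](C)(C)C(C)(C)C | intermediate (not isolated)
11 | (2S)-8-bromo-5,7-bis(tert-butyldimethylsilyloxy)-4,6-dimethoxyflavan, i.e. the 2-phenylchromane, C4 epimers | COC1C[C@@H](c2ccccc2)Oc2c(Br)c(O[Si](C)(C)C(C)(C)C)c(OC)c(O[Si](C)(C)C(C)(C)C)c21 | intermediate
12 | (2S)-8-bromo-5,7-bis(tert-butyldimethylsilyloxy)-6-methoxyflavanone | COc1c(O[Si](C)(C)C(C)(C)C)c(Br)c2c(c1O[Si](C)(C)C(C)(C)C)C(=O)C[C@@H](c1ccccc1)O2 | intermediate
13 | tributyl(3-methylbut-2-en-1-yl)stannane | CCCC[Sn](CCCC)(CCCC)CC=C(C)C | starting material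
14 | (2S)-5,7-bis(tert-butyldimethylsilyloxy)-6-methoxy-8-(3-methylbut-2-en-1-yl)flavanone | COc1c(O[Si](C)(C)C(C)(C)C)c(CC=C(C)C)c2c(c1O[Si](C)(C)C(C)(C)C)C(=O)C[C@@H](c1ccccc1)O2 | intermediate
15 | agrandol, (2S)-5,7-dihydroxy-6-methoxy-8-(3-methylbut-2-en-1-yl)flavanone | COc1c(O)c(CC=C(C)C)c2c(c1O)C(=O)C[C@@H](c1ccccc1)O2 | target

## Step count and least certain steps

Total step count: 8. Longest linear sequence: 8 steps (1 to 15); 7, 8 and 13 are commercial and enter directly.

**Step 5 (key step, proposed new method).** The most likely failure is poor enantiofacial discrimination at C2. The pentasubstituted oxocarbenium ion, with two bulky silyl ethers and a bromine, may not be held tightly in the pocket of the confined acid. Also, C3–C4 and O1–C2 need not form in one event, so the open benzylic cation can rotate before the oxygen closes the ring. A second risk is slow addition: styrene is a weak nucleophile and the cation is stabilised by three oxygen donors, which leaves time for acid-induced oligomerisation of styrene. The fallback uses known chemistry and sets out from 6. The condensation with 7 and 8 is run with an achiral strong acid (catalytic CF3SO3H, CH2Cl2, −20 °C), which is the known racemic reaction, to give racemic 8-bromo-5,7-bis(tert-butyldimethylsilyloxy)-4,6-dimethoxyflavan F1. Oxidation with DDQ in wet CH2Cl2, as in step 6, gives racemic 8-bromo-5,7-bis(tert-butyldimethylsilyloxy)-6-methoxyflavanone F2. F2 is then subjected to kinetic resolution by Noyori asymmetric transfer hydrogenation with RuCl(p-cymene)[(R,R)-TsDPEN] and HCO2H/Et3N, stopped near half conversion. The (2R) ketone should be reduced to (2R,4R)-8-bromo-5,7-bis(tert-butyldimethylsilyloxy)-6-methoxyflavan-4-ol F3, which is separated, and the unreacted (2S) ketone is 12, where the route is rejoined. The mirror-image catalyst would be taken if the matched pairing proved to be the reverse. The price is the loss of half the material.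

**Step 6.** The most likely failure is slow or incomplete hydride abstraction. Peri strain with the 5-silyloxy group pushes the C4 methoxy group pseudo-axial and leaves the C4–H bond near the plane of ring A, where overlap with the π system is poor. Elimination of methanol across C3–C4 followed by over-oxidation of ring C can then compete. The fallback sets out from 11. The C4 methyl ether is hydrolysed with pyridinium p-toluenesulfonate in wet acetone (ionisation to the ring A-stabilised cation and capture by water) to (2S)-8-bromo-5,7-bis(tert-butyldimethylsilyloxy)-6-methoxyflavan-4-ol F4. F4 is oxidised with Dess–Martin periodinane (NaHCO3, CH2Cl2) to 12, where the route is rejoined.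

**Step 7.** The most likely failure is sluggish coupling with competing protodebromination and partial allylic transposition to the 1,1-dimethylallyl isomer. The aryl–palladium intermediate is flanked by two ortho oxygen substituents, and the prenyl group is a bulky, ambident partner. The fallback sets out from 12. Stille coupling with the smaller allyltributylstannane (Pd(PPh3)4, DMF, 90 °C), where transposition is without consequence, gives (2S)-8-allyl-5,7-bis(tert-butyldimethylsilyloxy)-6-methoxyflavanone F5. Cross-metathesis of F5 with 2-methyl-2-butene, using the second-generation Grubbs catalyst (H2IMes)(PCy3)Cl2Ru=CHPh in CH2Cl2 at 40 °C, builds the trisubstituted alkene and returns to the route at 14.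

**Step 3.** The most likely failure is loss of a silyl group to the magnesium methoxide formed during the reaction at reflux, together with incomplete conversion because the reacting carbon lies next to a bulky silyloxy group. The fallback sets out from 4 and replaces the magnesium phenoxide/formaldehyde redox process by an electrophilic formylation. Vilsmeier–Haack reaction (POCl3, DMF, 0 °C) gives N-{[2,4-bis(tert-butyldimethylsilyloxy)-6-hydroxy-3-methoxyphenyl]methylidene}-N-methylmethanaminium chloride F6, which is hydrolysed with aqueous sodium acetate to 5, where the route is rejoined. The para carbon is blocked and both ortho carbons are equivalent, so the regiochemistry is the same.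

## Further compounds

F1 | step 5 | racemic 8-bromo-5,7-bis(tert-butyldimethylsilyloxy)-4,6-dimethoxyflavan (C4 epimers) | COC1CC(c2ccccc2)Oc2c(Br)c(O[Si](C)(C)C(C)(C)C)c(OC)c(O[Si](C)(C)C(C)(C)C)c21
F2 | step 5 | racemic 8-bromo-5,7-bis(tert-butyldimethylsilyloxy)-6-methoxyflavanone | COc1c(O[Si](C)(C)C(C)(C)C)c(Br)c2c(c1O[Si](C)(C)C(C)(C)C)C(=O)CC(c1ccccc1)O2
F3 | step 5 | (2R,4R)-8-bromo-5,7-bis(tert-butyldimethylsilyloxy)-6-methoxyflavan-4-ol | COc1c(O[Si](C)(C)C(C)(C)C)c(Br)c2c(c1O[Si](C)(C)C(C)(C)C)[C@H](O)C[C@H](c1ccccc1)O2
F4 | step 6 | (2S)-8-bromo-5,7-bis(tert-butyldimethylsilyloxy)-6-methoxyflavan-4-ol (C4 epimers) | COc1c(O[Si](C)(C)C(C)(C)C)c(Br)c2c(c1O[Si](C)(C)C(C)(C)C)C(O)C[C@@H](c1ccccc1)O2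
F5 | step 7 | (2S)-8-allyl-5,7-bis(tert-butyldimethylsilyloxy)-6-methoxyflavanone | COc1c(O[Si](C)(C)C(C)(C)C)c(CC=C)c2c(c1O[Si](C)(C)C(C)(C)C)C(=O)C[C@@H](c1ccccc1)O2
F6 | step 3 | N-{[2,4-bis(tert-butyldimethylsilyloxy)-6-hydroxy-3-methoxyphenyl]methylidene}-N-methylmethanaminium chloride | C[N+](C)=Cc1c(O)cc(O[Si](C)(C)C(C)(C)C)c(OC)c1O[Si](C)(C)C(C)(C)C.[Cl-]
A1 | alternative 1 | 5-ethoxy-6-methoxy-2-(3-methylbut-2-en-1-yl)-3-(triisopropylsilyloxy)phenol | CCOc1cc(O[Si](C(C)C)(C(C)C)C(C)C)c(CC=C(C)C)c(O)c1OC
A2 | alternative 1 | 3-ethoxy-4-methoxycyclobut-2-en-1-one | CCOC1=CC(=O)C1OC
A3 | alternative 1 | triisopropyl[(5-methylhex-4-en-1-yn-1-yl)oxy]silane | CC(C)=CCC#CO[Si](C(C)C)(C(C)C)C(C)C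
A4 | alternative 2 | 1-[2-(benzyloxy)-4,6-bis(tert-butyldimethylsilyloxy)-5-methoxy-3-(3-methylbut-2-en-1-yl)phenyl]-2-diazoethan-1-one | [N-]=[N+]=CC(=O)c1c(OCc2ccccc2)c(CC=C(C)C)c(O[Si](C)(C)C(C)(C)C)c(OC)c1O[Si](C)(C)C(C)(C)C
A5 | alternative 2 | (2S)-5,7-bis(tert-butyldimethylsilyloxy)-6-methoxy-8-(3-methylbut-2-en-1-yl)flavanone (identical with 14) | CC(C)=CCc1c(O[Si](C)(C)C(C)(C)C)c(OC)c(O[Si](C)(C)C(C)(C)C)c2c1O[C@H](c1ccccc1)CC2=O
A6 | alternative 3 | (1S)-3-[2-bromo-5-methoxy-4,6-bis(methoxymethoxy)-3-(3-methylbut-2-en-1-yl)phenyl]-3-(tert-butyldimethylsilyloxy)-1-phenylpropan-1-ol (C3 epimers) | CC(C)=CCc1c(OCOC)c(OC)c(OCOC)c(C(C[C@H](O)c2ccccc2)O[Si](C)(C)C(C)(C)C)c1Br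
A7 | alternative 3 | (2S)-4-(tert-butyldimethylsilyloxy)-6-methoxy-5,7-bis(methoxymethoxy)-8-(3-methylbut-2-en-1-yl)flavan (C4 epimers) | CC(C)=CCc1c(OCOC)c(OC)c(OCOC)c2c1O[C@H](c1ccccc1)CC2O[Si](C)(C)C(C)(C)C
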